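Links are the product here, and the question is how much of what became links, isomer of the product or over-reaction product is still links when the vessel is read, the selectivity to links.

    links → over-reaction product (k1 = 5.35 × 10⁻⁴ s⁻¹)
    first end groups + second end groups ⇌ links + by-product (K2 = 4.6, k2 = 0.00612 M⁻¹ s⁻¹)
    links ⇌ isomer of the product (K3 = 2.59, k3 = 1.15 × 10⁻⁴ s⁻¹)

| setting | Sunday's | Saturday's | Thursday's | Friday's |
|---|---|---|---|---|
| first end groups | 2.1 M | 2.1 M | 2.1 M | 2.1 M |
| second end groups | 2.14 M | 2.14 M (fed, over 1.60 h) | 2.14 M | 2.14 M |
| remark | a single well-mixed tank run continuously and read at steady state, 2.0 h in it on average | all but second end groups at the start; second end groups goes in evenly over 1.60 h, the run ends at 2.0 h | one stirred flow tank at steady state, fed with the mixture as stated, mean residence time 6.00 h | a closed flask charged with all of it at once and left for 2.0 h |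
| time |  | 2.0 h |  | 2.0 h |

- the set-up with the highest share of links in all that became links or isomer of the product or over-reaction product, at the outlet or at the end ("none" if the first two lie within 2 percentage points) (Sunday's / Saturday's / Thursday's / Friday's / none)
- share of links in all that became links or isomer of the product or over-reaction product, at the outlet or at the end, Sunday's
- share of links in all that became links or isomer of the product or over-reaction product, at the outlet or at the end, Saturday's
- share of links in all that became links or isomer of the product or over-reaction product, at the outlet or at the end, Thursday's
- share of links in all that became links or isomer of the product or over-reaction product, at the outlet or at the end, Friday's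

- the stated concentrations are those of everything mixed, before any reaction; amounts are the same in each set-up
- the feed brings no volume worth counting
- run time (Saturday's): 2.0 h

With the coupling of first and second end groups by itself, links are the one form of the three that arises, and the share stands at 100 %. Now add the turning of links into over-reaction product. In Sunday's tank at steady state, over-reaction product leaves in the outflow as fast as it forms, so it stands to links as the drain number, the rate constant of that step times the residence time: 3.85. This holds whatever the coupling does, and the fraction left as links drops to 20.6 %.

Then comes the isomer, with its way back. In Sunday's tank it stands to links as 0.627, the forward constant times the residence time, divided by one plus the backward constant times the residence time. That is a smaller drain than the first. Together they give the kept fraction, one over one plus both ratios, the part of the three products still links at a tank outlet: 18.3 % for Sunday's. Thursday's longer stay gives 7.23 %. The hand reckoning stops there: it commits to Sunday's over Thursday's and puts no figure on Saturday's or Friday's, which are not tanks at steady state.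

The forecast names Sunday's, with 18.25 % for Sunday's, 13 % for Saturday's, 7.23 % for Thursday's and 4.6 % for Friday's. For the tanks it says “steady-state balances give the share exactly”, the same balances as above. Its Friday's figure comes from hand stepping.

The simulation gives Sunday's as best: 18.3 % for Sunday's, 12.6 % for Saturday's, 7.23 % for Thursday's and 4.55 % for Friday's.

The back-mixing in the tank is the main reason why Sunday's share stands above Friday's: with it taken away, the same charge gives 4.55 % and not 18.3 %. Sunday's outlet holds 57.7 % of the first end groups charged as over-reaction product and 15.0 % as links, a ratio of 3.85 beside the drain number 3.85. For Sunday's tank at ten times the residence time, the kept fraction comes to 2.41 %, and that run reads 2.41 %.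

The rate constants are invented; the rest is arithmetic.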